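The C3–O and C6–O bonds are the disconnection on which the route rests. In the target, the C3 acetate and the C6 hydroxyl are cis and 1,4-related across the C4=C5 alkene of the cyclohexene ring, the retron of a palladium-catalysed 1,4-diacyloxylation of a C3–C6 diene. In one operation the key step should add acetate to C3 and a readily cleaved trifluoroacetate to C6, both on the α face, setting two stereocentres and leaving C6 distinguishable from the C2 and C3 acetates. Its precursor is the cyclohexa-3,5-diene that already carries the β tertiary hydroxyl and α benzoyloxymethyl group at C1 and the α acetate at C2, fixed by a Sharpless epoxidation followed by titanium-directed opening with acetic acid.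

Key step: step 8

Locants used throughout: C1 is the quaternary carbinol carbon, C7 its CH2O carbon, C2 and C3 the acetoxy carbons, C4=C5 the alkene, C6 the secondary carbinol; α is the ring face of C7, β that of the C1 hydroxyl.

Remark on step 8: a carboxylate bound to palladium can also be delivered to the allyl terminus on the metal's own face, which across a six-membered ring would give the trans isomer; a catalytic chloride ligand (LiCl) is therefore included so that both C–O bonds form by external attack.

Remark on step 6: the dibromide may form as either trans diastereomer; both give the same diene, and one is drawn.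

Step 1
Reactants: 1 buta-1,3-diene; 2 methyl propiolate
Product: 3 methyl cyclohexa-1,4-diene-1-carboxylate
Conditions: 1 (excess), BHT (cat.), toluene, sealed tube, 110 °C
Reagents that add atoms: none
Why: Thermal Diels–Alder cycloaddition of the alkynoate with the symmetrical diene gives the 1,4-diene ester directly, with no regiochemical or stereochemical issue.

Step 2
Reactants: 3 methyl cyclohexa-1,4-diene-1-carboxylate
Product: 4 (cyclohexa-1,4-dien-1-yl)methanol
Conditions: i-Bu2AlH (2.2 equiv), CH2Cl2, −78 → 0 °C; aqueous Rochelle salt work-up
Reagents that add atoms: none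
Why: 1,2-Reduction of the unsaturated ester with an aluminium hydride should stop at the allylic alcohol and leave both alkenes untouched.

Step 3
Reactants: 4 (cyclohexa-1,4-dien-1-yl)methanol
Product: 5 [(1S,6S)-7-oxabicyclo[4.1.0]hept-3-en-1-yl]methanol (C1–C2 β-epoxide)
Conditions: Ti(OiPr)4 (10 mol%), diethyl L-(+)-tartrate (12 mol%), t-BuOOH (2 equiv), 4 Å molecular sieves, CH2Cl2, −20 °C
Reagents that add atoms: tert-butyl hydroperoxide, CC(C)(C)OO
Why: Katsuki–Sharpless asymmetric epoxidation touches only the allylic alkene, and for this 2,3E-disubstituted allylic alcohol the facial rule for the L-(+)-tartrate catalyst places oxygen on the face that becomes β, setting C1 (S at this stage).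

Step 4
Reactants: 5 [(1S,6S)-7-oxabicyclo[4.1.0]hept-3-en-1-yl]methanol
Product: 6 (1R,6S)-6-hydroxy-6-(hydroxymethyl)cyclohex-3-en-1-yl acetate (C2 α-acetate, C1 β-hydroxyl)
Conditions: Ti(OiPr)4 (1.5 equiv), AcOH (2 equiv), CH2Cl2, 0 → 20 °C; aqueous tartaric acid work-up
Reagents that add atoms: acetic acid, CC(=O)O
Why: In the titanium-mediated regioselective opening of a 2,3-epoxy alcohol the metal binds the C7 oxygen and the epoxide, so acetate should attack the ring carbon distal to the hydroxymethyl group (C2) in an SN2, trans-diaxial sense, inverting C2 to the α acetate while the C1–O bond stays intact.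

Step 5
Reactants: 6 (1R,6S)-6-hydroxy-6-(hydroxymethyl)cyclohex-3-en-1-yl acetate
Product: 7 [(1S,6R)-6-acetoxy-1-hydroxycyclohex-3-en-1-yl]methyl benzoate
Conditions: BzCl (1.05 equiv), pyridine, CH2Cl2, −20 → 0 °C
Reagents that add atoms: benzoyl chloride, O=C(Cl)c1ccccc1
Why: Pyridine-mediated O-acylation at low temperature should discriminate cleanly between the primary C7 hydroxyl and the hindered tertiary C1 hydroxyl.

Step 6
Reactants: 7 [(1S,6R)-6-acetoxy-1-hydroxycyclohex-3-en-1-yl]methyl benzoate
Product: 8 [(1S,2R,4R,5R)-2-acetoxy-4,5-dibromo-1-hydroxycyclohexyl]methyl benzoate (trans-4,5-dibromide)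
Conditions: Br2 (1.05 equiv), CH2Cl2, −78 °C
Reagents that add atoms: bromine, BrBr
Why: Electrophilic anti addition of bromine through a bromonium ion to the only alkene should give the trans-dibromide, bromide capture at low temperature outrunning participation by the tertiary hydroxyl; the C4/C5 configuration is erased in step 7.

Step 7
Reactants: 8 [(1S,2R,4R,5R)-2-acetoxy-4,5-dibromo-1-hydroxycyclohexyl]methyl benzoate
Product: 9 [(1S,6R)-6-acetoxy-1-hydroxycyclohexa-2,4-dien-1-yl]methyl benzoate (the C3–C6 diene)
Conditions: DBU (4 equiv), THF, 20 → 50 °C
Reagents that add atoms: none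
Why: Twofold E2 dehydrobromination with the non-nucleophilic amidine removes H3/Br4 and H6/Br5 to give the conjugated diene; C1 has no hydrogen and C2 is not involved, so both stereocentres persist.

Step 8
Reactants: 9 [(1S,6R)-6-acetoxy-1-hydroxycyclohexa-2,4-dien-1-yl]methyl benzoate
Product: 10 [(1R,2S,5R,6R)-5,6-diacetoxy-1-hydroxy-2-(trifluoroacetoxy)cyclohex-3-en-1-yl]methyl benzoate (C6 trifluoroacetate of the target)
Conditions: Pd(OAc)2 (5 mol%), LiCl (10 mol%), 1,4-benzoquinone (2 equiv), LiO2CCF3 (3 equiv), AcOH, 20 °C
Reagents that add atoms: acetic acid, CC(=O)O; lithium trifluoroacetate, [Li+].[O-]C(=O)C(F)(F)F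
Why: Divalent palladium should bind the C3–C6 diene on the β face, the side of the small and potentially coordinating C1 hydroxyl and the C2 hydrogen (the α face carries the C2 acetate and the C7 arm), acetic acid then attacks C3 from outside, anti to the metal, to give a C4–C5–C6 η3-allyl complex, and with chloride holding the site from which a bound carboxylate could otherwise migrate, trifluoroacetate attacks C6, again anti, while benzoquinone takes up the zerovalent palladium released. The closest known reaction type is the Pd(OAc)2/benzoquinone 1,4-diacyloxylation of cyclohexa-1,3-dienes in acetic acid, in its cis-selective chloride-modified form and in its acetate/trifluoroacetate form. No ring is closed. C3 (R) and C6 (S) are both fixed by the anti relationship between each incoming oxygen and the β-bound metal, so the two new C–O bonds are α, cis to each other and to the C2 acetate. Selectivity is needed in face (secured by the C1/C2 substituents), in 1,4- over 1,2-addition (the new C3 acetoxy group deactivates the adjacent allyl terminus C4) and in the placement of the two carboxylates (acetic acid, the abundant nucleophile, adds first at the terminus remote from the quaternary C1, whereas addition of trifluoroacetate to the diene complex should be reversible and unproductive, as chloride addition is in chloroacetoxylation). Free trifluoroacetic acid is left out and the temperature kept at 20 °C so that the tertiary dienyl carbinol, which could lose water and aromatise, meets only buffered acetic acid.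

Step 9
Reactants: 10 [(1R,2S,5R,6R)-5,6-diacetoxy-1-hydroxy-2-(trifluoroacetoxy)cyclohex-3-en-1-yl]methyl benzoate (used crude)
Product: 11 [(1R,2S,5R,6R)-5,6-diacetoxy-1,2-dihydroxycyclohex-3-en-1-yl]methyl benzoate (CNP0130780.2)
Conditions: NaHCO3 (0.2 equiv), MeOH, 0 °C
Reagents that add atoms: none
Why: Transesterification of a trifluoroacetate with methanol is far faster than that of acetates or a benzoate, so buffered methanol should free only the C6 hydroxyl without touching any stereocentre.

Compound list
1 | buta-1,3-diene | C=CC=C | starting material
2 | methyl propiolate | C#CC(=O)OC | starting material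
3 | methyl cyclohexa-1,4-diene-1-carboxylate | COC(=O)C1=CCC=CC1 | intermediate
4 | (cyclohexa-1,4-dien-1-yl)methanol | OCC1=CCC=CC1 | intermediate
5 | [(1S,6S)-7-oxabicyclo[4.1.0]hept-3-en-1-yl]methanol | OC[C@]12O[C@H]1CC=CC2 | intermediate
6 | (1R,6S)-6-hydroxy-6-(hydroxymethyl)cyclohex-3-en-1-yl acetate | CC(=O)O[C@@H]1CC=CC[C@]1(O)CO | intermediate
7 | [(1S,6R)-6-acetoxy-1-hydroxycyclohex-3-en-1-yl]methyl benzoate | CC(=O)O[C@@H]1CC=CC[C@]1(O)COC(=O)c1ccccc1 | intermediate
8 | [(1S,2R,4R,5R)-2-acetoxy-4,5-dibromo-1-hydroxycyclohexyl]methyl benzoate (trans-dibromide; the (4S,5S) trans isomer may accompany it and converges) | CC(=O)O[C@@H]1C[C@@H](Br)[C@H](Br)C[C@]1(O)COC(=O)c1ccccc1 | intermediate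
9 | [(1S,6R)-6-acetoxy-1-hydroxycyclohexa-2,4-dien-1-yl]methyl benzoate | CC(=O)O[C@@H]1C=CC=C[C@]1(O)COC(=O)c1ccccc1 | intermediate
10 | [(1R,2S,5R,6R)-5,6-diacetoxy-1-hydroxy-2-(trifluoroacetoxy)cyclohex-3-en-1-yl]methyl benzoate | CC(=O)O[C@@H]1[C@H](OC(C)=O)C=C[C@H](OC(=O)C(F)(F)F)[C@]1(O)COC(=O)c1ccccc1 | intermediate
11 | [(1R,2S,5R,6R)-5,6-diacetoxy-1,2-dihydroxycyclohex-3-en-1-yl]methyl benzoate | CC(=O)O[C@@H]1[C@H](OC(C)=O)C=C[C@H](O)[C@]1(O)COC(=O)c1ccccc1 | target

Total step count: 9. Longest linear sequence: 9 steps (fully linear from 1 and 2).

Steps most likely to fail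

Step 8 carries the risk of the route. Several processes may go wrong:
- the second carboxylate may be delivered from the metal's own face, giving the trans arrangement;
- acetic acid or chloride may compete with trifluoroacetate for the allyl terminus, so that C6 is no longer differentiated;
- the two carboxylates may add in the reverse orientation, or the second may add at C4 (1,2-addition);
- the tertiary dienyl carbinol may lose water and aromatise in the acidic medium.

The fallback sets out from diene 9 and exchanges the acetate/trifluoroacetate pair for the acetate/chloride pair. Cis-1,4-chloroacetoxylation (Pd(OAc)2, LiCl in excess, LiOAc, 1,4-benzoquinone, AcOH, 20 °C) should place acetate at C3 and chloride at C6, both α, to give the C3 α-acetoxy C6 α-chloro compound F1. Because the C6 chloride is trans to the C1 hydroxyl, DBU in CH2Cl2 at 0 °C should close the chlorohydrin to the C1–C6 β-epoxide F2 with inversion at C6. Dilute HClO4 in THF–water at 0 °C should then open this vinyl epoxide at the allylic carbon C6 with a second inversion, which returns the α hydroxyl and rejoins the route at target 11.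

Step 4 may suffer from transfer of the acetyl group from the C2 oxygen to the neighbouring primary hydroxyl or to isopropoxide on titanium, which would blur the C2/C7 differentiation, or from competing attack at the tertiary carbon C1. The fallback sets out from epoxy alcohol 5 and separates regiocontrol from acyl placement:
- the same titanium-mediated opening with benzoic acid should give the C2 benzoate, (1R,6S)-6-hydroxy-6-(hydroxymethyl)cyclohex-3-en-1-yl benzoate F3;
- K2CO3 in methanol removes the benzoate to give the triol (1S,2R)-1-(hydroxymethyl)cyclohex-4-ene-1,2-diol F4;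
- BzCl in pyridine at −20 °C acylates the primary hydroxyl to give [(1S,6R)-1,6-dihydroxycyclohex-3-en-1-yl]methyl benzoate F5;
- Ac2O, pyridine and catalytic DMAP at 0 °C acetylate the secondary C2 hydroxyl, rejoining the route at compound 7.

Step 7 (together with step 6) may fail in three ways. The bromonium ion may be intercepted by the tertiary hydroxyl. After the first loss of HBr, the allylic bromide may be captured by a neighbouring ester carbonyl or by the carbinol instead of eliminating. The sensitive dienol may aromatise on prolonged exposure to base and heat. The fallback sets out from alkene 7 and avoids both the bromonium ion and the second elimination. Wohl–Ziegler allylic bromination (NBS, AIBN cat., PhCF3, 80 °C) should give the allylic bromide [(1S,6R)-6-acetoxy-4-bromo-1-hydroxycyclohex-2-en-1-yl]methyl benzoate F6, as C4 epimers with minor allylic isomers that converge. A single elimination with DBU in THF at 20 °C then rejoins the route at diene 9.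

Further compounds
F1 | step 8 | (C1 β-hydroxy, C2 α-acetoxy, C3 α-acetoxy, C6 α-chloro)cyclohex-4-en-1-ylmethyl benzoate | CC(=O)O[C@@H]1[C@H](OC(C)=O)C=C[C@H](Cl)[C@]1(O)COC(=O)c1ccccc1
F2 | step 8 | (C2 α-acetoxy, C3 α-acetoxy, C1–C6 β-epoxy)cyclohex-4-en-1-ylmethyl benzoate | CC(=O)O[C@@H]1[C@H](OC(C)=O)C=C[C@H]2O[C@@]12COC(=O)c1ccccc1
F3 | step 4 | (1R,6S)-6-hydroxy-6-(hydroxymethyl)cyclohex-3-en-1-yl benzoate | O=C(O[C@@H]1CC=CC[C@]1(O)CO)c1ccccc1
F4 | step 4 | (1S,2R)-1-(hydroxymethyl)cyclohex-4-ene-1,2-diol | O[C@@H]1CC=CC[C@]1(O)CO
F5 | step 4 | [(1S,6R)-1,6-dihydroxycyclohex-3-en-1-yl]methyl benzoate | O[C@@H]1CC=CC[C@]1(O)COC(=O)c1ccccc1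
F6 | step 7 | [(1S,6R)-6-acetoxy-4-bromo-1-hydroxycyclohex-2-en-1-yl]methyl benzoate (epimeric at the bromine-bearing carbon) | CC(=O)O[C@@H]1CC(Br)C=C[C@]1(O)COC(=O)c1ccccc1
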